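The synthesis rests on cutting both aryl–CH2 bonds of ring A, C3'–CH2 and C5'–CH2, back to oxygen. Each prenyl group sits ortho to a phenolic oxygen (C3' beside O2' and O4', C5' beside O4'), so a chalcone carrying 2-methylbut-3-en-2-yl ethers on O2' and O4' should deliver both in one thermal operation: two [3,3] shifts with allylic inversion that also unmask the two ring A phenols. The precursor is the E-chalcone bis(tertiary allyl) ether with the ring B phenol masked as a methoxymethyl ether, assembled by CuCl2-catalysed propargylation, semi-hydrogenation and Claisen–Schmidt condensation; acid then frees the last phenol.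

Key step: step 5

Remark on the chemistry: ring A is the ketone-bearing ring (primed locants, C1' = acyl carbon) and ring B the 4-hydroxyphenyl ring; the E-alkene is the only stereo-element of the target, and the stereocentre of the transient aldol 8 (racemic) disappears on dehydration.

Step 1
Reactants: 1 2,4-dihydroxyacetophenone; 2 2-methylbut-3-yn-2-ol
Product: 4 1-[2,4-bis(2-methylbut-3-yn-2-yloxy)phenyl]ethan-1-one, via 2-methylbut-3-yn-2-yl trifluoroacetate 3 (not isolated)
Conditions: 2 (3 equiv), (CF3CO)2O, DBU, MeCN, 0 °C; then 1, DBU, CuCl2·2H2O (cat.), MeCN, 0 °C → rt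
Reagents that add atoms: none
Why: CuCl2-catalysed substitution of a tertiary propargylic ester by a phenoxide (the metalated alkyne ionises to an allenylidene-type electrophile that is captured at the tertiary carbon) is a standard route to aryl 1,1-dimethylpropargyl ethers; DBU deprotonates even the hydrogen-bonded 2-OH and the excess of ester 3, for which the anhydride serves only as activator of 2, should drive the second etherification.

Step 2
Reactants: 4 1-[2,4-bis(2-methylbut-3-yn-2-yloxy)phenyl]ethan-1-one
Product: 5 1-[2,4-bis(2-methylbut-3-en-2-yloxy)phenyl]ethan-1-one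
Conditions: H2 (1 atm), Pd/CaCO3 poisoned with Pb(OAc)2, quinoline, EtOAc, rt; stopped at 2 equiv H2 uptake; concentrated below 35 °C
Reagents that add atoms: none
Why: Lindlar-type semi-hydrogenation reduces the two terminal alkynes to vinyl groups much faster than the resulting alkenes, and the aryl ketone and the tertiary C–O bonds should be untouched on the poisoned catalyst at room temperature.

Step 3
Reactants: 6 4-hydroxybenzaldehyde
Product: 7 4-(methoxymethoxy)benzaldehyde
Conditions: MOMCl, K2CO3, acetone, 0 °C → rt
Reagents that add atoms: chloromethyl methyl ether (MOMCl), COCCl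
Why: Williamson-type O-alkylation of the phenoxide by the highly reactive α-chloro ether gives the base-stable acetal, the aldehyde being inert to K2CO3 in acetone.

Step 4
Reactants: 5 1-[2,4-bis(2-methylbut-3-en-2-yloxy)phenyl]ethan-1-one; 7 4-(methoxymethoxy)benzaldehyde
Product: 9 (E)-1-[2,4-bis(2-methylbut-3-en-2-yloxy)phenyl]-3-[4-(methoxymethoxy)phenyl]prop-2-en-1-one, via racemic aldol adduct 8 (not isolated)
Conditions: KOH, EtOH–H2O, 0 °C → rt
Reagents that add atoms: none
Why: Claisen–Schmidt condensation, in which the methyl ketone enolate adds to the non-enolisable aldehyde and aldol 8 loses water by E1cB elimination to the thermodynamically preferred E-enone; with both ring A oxygens etherified no flavanone can form, and the tertiary allyl ethers and the acetal are stable to base at room temperature.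

Step 5
Reactants: 9 (E)-1-[2,4-bis(2-methylbut-3-en-2-yloxy)phenyl]-3-[4-(methoxymethoxy)phenyl]prop-2-en-1-one
Product: 11 (E)-1-[2,4-dihydroxy-3,5-bis(3-methylbut-2-en-1-yl)phenyl]-3-[4-(methoxymethoxy)phenyl]prop-2-en-1-one, via mono-rearranged 2'-phenol 10 (not isolated)
Conditions: PhNEt2 (degassed), 130 °C, Ar, dark
Reagents that add atoms: none
Why: Both ethers are aryl tertiary-allyl ethers set up for the aromatic Claisen rearrangement: in a concerted six-electron, chair-like transition state the vinyl CH2 bonds to the ring carbon ortho to the ether oxygen while the O–C(quaternary) bond gives way, and the cyclohexa-2,4-dienone formed enolises to the phenol, the end-for-end turn of the allyl unit converting each O-(1,1-dimethylallyl) group into a C-(3-methylbut-2-enyl) group. The closest known reaction type is the thermal ortho-Claisen rearrangement of aryl 1,1-dimethylallyl ethers to ortho-prenylphenols, which for such tertiary ethers needs only about 110–140 °C, mild enough to leave the enone and the acetal alone. No ring is closed and no stereocentre is created; the E-alkene is a spectator and is protected by excluding light. The step needs site selectivity: the 2'-ether, twisted by the neighbouring acyl group, has C3' as its only free ortho carbon (C1' is acylated) and should move first to give 10, after which the 4'-ether finds C3' blocked and can end productively only at C5'. Should the 4'-ether move first instead, it should still choose C5', because C3' is buried between two tertiary ether groups and no chelated 2'-OH is yet present to steer it to C3', so both orders converge on 11. The weakly basic solvent buffers traces of acid that would otherwise ionise the tertiary allyl ethers or cyclise the new ortho-prenylphenols.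

Step 6
Reactants: 11 (E)-1-[2,4-dihydroxy-3,5-bis(3-methylbut-2-en-1-yl)phenyl]-3-[4-(methoxymethoxy)phenyl]prop-2-en-1-one
Product: 12 (E)-1-[2,4-dihydroxy-3,5-bis(3-methylbut-2-en-1-yl)phenyl]-3-(4-hydroxyphenyl)prop-2-en-1-one
Conditions: 3 M aq. HCl, MeOH, rt → 45 °C
Reagents that add atoms: none
Why: Acid-catalysed acetal exchange with methanol (methoxymethyl ether cleavage) frees the ring B phenol, and dilute acid at mild temperature is chosen so that the prenyl alkenes are not protonated into chromans and the chelated 2'-hydroxychalcone does not isomerise to a flavanone.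

Compound list
1 | 2,4-dihydroxyacetophenone | CC(=O)c1ccc(O)cc1O | starting material
2 | 2-methylbut-3-yn-2-ol | CC(C)(O)C#C | starting material
3 | 2-methylbut-3-yn-2-yl trifluoroacetate | C#CC(C)(C)OC(=O)C(F)(F)F | intermediate
4 | 1-[2,4-bis(2-methylbut-3-yn-2-yloxy)phenyl]ethan-1-one | CC(=O)c1ccc(OC(C)(C)C#C)cc1OC(C)(C)C#C | intermediate
5 | 1-[2,4-bis(2-methylbut-3-en-2-yloxy)phenyl]ethan-1-one | CC(=O)c1ccc(OC(C)(C)C=C)cc1OC(C)(C)C=C | intermediate
6 | 4-hydroxybenzaldehyde | O=Cc1ccc(O)cc1 | starting material
7 | 4-(methoxymethoxy)benzaldehyde | COCOc1ccc(C=O)cc1 | intermediate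
8 | 1-[2,4-bis(2-methylbut-3-en-2-yloxy)phenyl]-3-hydroxy-3-[4-(methoxymethoxy)phenyl]propan-1-one (racemic) | C=CC(C)(C)Oc1ccc(C(=O)CC(O)c2ccc(OCOC)cc2)c(OC(C)(C)C=C)c1 | intermediate
9 | (E)-1-[2,4-bis(2-methylbut-3-en-2-yloxy)phenyl]-3-[4-(methoxymethoxy)phenyl]prop-2-en-1-one | C=CC(C)(C)Oc1ccc(C(=O)/C=C/c2ccc(OCOC)cc2)c(OC(C)(C)C=C)c1 | intermediate
10 | (E)-1-[2-hydroxy-3-(3-methylbut-2-en-1-yl)-4-(2-methylbut-3-en-2-yloxy)phenyl]-3-[4-(methoxymethoxy)phenyl]prop-2-en-1-one | C=CC(C)(C)Oc1ccc(C(=O)/C=C/c2ccc(OCOC)cc2)c(O)c1CC=C(C)C | intermediate
11 | (E)-1-[2,4-dihydroxy-3,5-bis(3-methylbut-2-en-1-yl)phenyl]-3-[4-(methoxymethoxy)phenyl]prop-2-en-1-one | COCOc1ccc(/C=C/C(=O)c2cc(CC=C(C)C)c(O)c(CC=C(C)C)c2O)cc1 | intermediate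
12 | (E)-1-[2,4-dihydroxy-3,5-bis(3-methylbut-2-en-1-yl)phenyl]-3-(4-hydroxyphenyl)prop-2-en-1-one | CC(C)=CCc1cc(C(=O)/C=C/c2ccc(O)cc2)c(O)c(CC=C(C)C)c1O | target

Total step count: 6
Longest linear sequence: 5 steps (steps 1, 2, 4, 5 and 6; step 3 is a one-step side branch).

Steps most likely to fail

Step 5. Site selection in the two sigmatropic shifts may go astray. If the 4'-ether migrates to C3' before the 2'-ether has moved, the 2'-ether is left without a free ortho carbon. It can then leave only by a Claisen–Cope (para) pathway, which would put a 1,1-dimethylallyl group on C5', or by fragmentation with loss of isoprene. Prolonged heating could also cyclise the 2'-hydroxychalcone. The fallback sets out from 1 and installs both prenyl groups by direct nuclear C-alkylation of the phenoxide. Prenyl bromide in aqueous KOH should give, after separation from mono-C-prenylated and O-prenylated material and with modest efficiency, 1-[2,4-dihydroxy-3,5-bis(3-methylbut-2-en-1-yl)phenyl]ethan-1-one F1. The non-chelated 4-OH is then capped with MOMCl and K2CO3 in acetone to give 1-[2-hydroxy-4-(methoxymethoxy)-3,5-bis(3-methylbut-2-en-1-yl)phenyl]ethan-1-one F2. Claisen–Schmidt condensation of F2 with 7 (KOH, EtOH) should give (E)-1-[2-hydroxy-4-(methoxymethoxy)-3,5-bis(3-methylbut-2-en-1-yl)phenyl]-3-[4-(methoxymethoxy)phenyl]prop-2-en-1-one F3. Treatment with HCl in MeOH as in step 6 removes both acetals, and the fallback comes back to the route at 12.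

Step 1. The second etherification, at the 2-OH that is hydrogen-bonded to and crowded by the acetyl group, may stall after mono-alkylation at the 4-OH. Trifluoroacetyl transfer to the phenol and oxidative alkyne dimerisation may also consume the reagent. The fallback sets out from 1 and forms both tertiary allyl ethers directly by Tsuji–Trost O-allylation. The reagent is tert-butyl 2-methylbut-3-en-2-yl carbonate F4, made from 2-methylbut-3-en-2-ol, n-BuLi and Boc2O. With catalytic Pd(PPh3)4 in THF at 0 °C, F4 ionises with loss of CO2 to a 1,1-dimethyl-π-allyl intermediate that phenoxides capture at the tertiary terminus under kinetic control. This comes back to the route at 5 and bypasses 4 and the semi-hydrogenation.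

Step 6. During acetal cleavage the acid may protonate the prenyl alkenes, which would then cyclise onto the neighbouring phenols, or it may isomerise the 2'-hydroxychalcone by intramolecular conjugate addition. The fallback avoids both the protecting group and the acid. It sets out from 5, which is condensed with unprotected 6 using excess KOH in EtOH–H2O; the aldehyde then reacts more slowly, as its phenoxide. This should give (E)-1-[2,4-bis(2-methylbut-3-en-2-yloxy)phenyl]-3-(4-hydroxyphenyl)prop-2-en-1-one F5. Heating F5 as in step 5 should bring about the double rearrangement and return to the route directly at 12.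

Further compounds
F1 | step 5 | 1-[2,4-dihydroxy-3,5-bis(3-methylbut-2-en-1-yl)phenyl]ethan-1-one | CC(=O)c1cc(CC=C(C)C)c(O)c(CC=C(C)C)c1O
F2 | step 5 | 1-[2-hydroxy-4-(methoxymethoxy)-3,5-bis(3-methylbut-2-en-1-yl)phenyl]ethan-1-one | CC(=O)c1cc(CC=C(C)C)c(OCOC)c(CC=C(C)C)c1O
F3 | step 5 | (E)-1-[2-hydroxy-4-(methoxymethoxy)-3,5-bis(3-methylbut-2-en-1-yl)phenyl]-3-[4-(methoxymethoxy)phenyl]prop-2-en-1-one | COCOc1ccc(/C=C/C(=O)c2cc(CC=C(C)C)c(OCOC)c(CC=C(C)C)c2O)cc1
F4 | step 1 | tert-butyl 2-methylbut-3-en-2-yl carbonate | C=CC(C)(C)OC(=O)OC(C)(C)C
F5 | step 6 | (E)-1-[2,4-bis(2-methylbut-3-en-2-yloxy)phenyl]-3-(4-hydroxyphenyl)prop-2-en-1-one | C=CC(C)(C)Oc1ccc(C(=O)/C=C/c2ccc(O)cc2)c(OC(C)(C)C=C)c1
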